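(The rate constants were drawn at random within sensible limits.)

Over 6.0 h, your hunch that the flasks convert about the same fraction looks right to us, and here is the quick number behind it.

    starting material + free catalyst → catalyst intermediate (k1 = 21 M⁻¹ min⁻¹)
    catalyst intermediate → free catalyst + product (k2 = 11 min⁻¹)
    2 free catalyst → spent catalyst A (k3 = 8.1 M⁻¹ min⁻¹)
    free catalyst + product → spent catalyst B (k4 = 0.011 M⁻¹ min⁻¹)

| flask | starting material | free catalyst | time |
|---|---|---|---|
| oak | 0.010 M | 0.23 mM | 6.0 h |
| larch | 0.030 M | 0.23 mM | 6.0 h |
| alder | 0.10 M | 0.23 mM | 6.0 h |

- for a step with 2 of a species take k times the square, and two of it per event
- "hardly changes" means that all values lie within two and a half points (for a concentration: within two and a half percent of the largest)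
- run time (oak): 6.0 h

1. [product] at the end for oak, larch, alder, in this order
2. the course of these numbers from the first flask to the last (rises, then falls / falls, then rises / hardly changes / falls all the way / rises all the way)

We take the self-reaction of the free catalyst as the main loss of catalyst from the round and treat the rest as corrections. The catalyst intermediate is the first correction. Even in alder, free catalyst is captured at 2.10 min⁻¹ per unit at the start, slower than the intermediate breaks down at 11 min⁻¹, so free catalyst is the resting state of the round. Poisoning is the second correction. With the alder charge counted as product, it costs free catalyst 0.00110 min⁻¹, less than the 0.00373 min⁻¹ of the self-reaction at the charge of free catalyst. We drop both.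

Free catalyst then falls as its charge divided by one plus x, where x is two times the self-reaction constant times the charge times the time, here 1.34. Starting material falls in a pseudo-first-order way, with the capture constant times [free catalyst] as its rate constant. Integrating gives the number to carry, the conversion exponent: the natural logarithm of the charge of starting material over what remains, equal to the capture constant over two times the self-reaction constant, times the logarithm of one plus x. It comes to 1.10. It holds no [starting material], so by this reckoning each flask converts 66.8% of its charge, and we commit to 0.00668 M, 0.0200 M and 0.0668 M.

The forecast gives 0.0066 M, 0.0197 M and 0.064 M, with the course rises all the way. It sits lower than ours in alder, on the ground that “product poisoning outweighs the protection of catalyst held as intermediate”.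

The flasks end at 0.00665 M, 0.0198 M and 0.0641 M, and the course rises all the way, as the forecast said.

In oak at 1.66 h the catalyst intermediate has a half-life of 0.063 min by its breakdown, far shorter than the 3.3 h of starting material by its capture, its making and using stand at a ratio of 0.999, and the exponent's 33.3% of charge left meets the 33% that oak holds at the end. Carried unchanged to alder, the same exponent again says 33.3%, and alder holds 36% of its charge at 6.00 h.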